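Per litre and hour, the ochre run shows what its percentages hide: ring grows evenly from 17.0% at 1.00 h to 68.9% at 4.00 h, with no slowing as solid substrate is used.

| flask | solid substrate | remark | time |
|---|---|---|---|
| ochre | 0.085 M | run made earlier |  |
| dawn | 0.10 M |  | 5.0 h |
| dusk | 0.15 M |  | 5.0 h |
| summer | 0.25 M |  | 5.0 h |
| noon | 0.30 M |  | 5.0 h |

ochre run (percent of the solid substrate charged)

| time / h | ring / % | open dimer / % |
|---|---|---|
| 0.250 | 1.6 | 0 |
| 0.500 | 6.7 | 0.5 |
| 1.00 | 17.0 | 0.3 |
| 2.00 | 34.8 | 0.6 |
| 4.00 | 68.9 | 0 |

(scatter of a reading: 1 percentage point)

- a species is counted by the solid substrate in it: one open dimer or side product counts as two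
- given per volume of solution although it is solid: solid substrate
- the analysis behind the earlier runs scatters by 1 percentage point, standard deviation
- at the start none of the solid substrate is in solution
- "hardly changes" means that all values lie within two and a half points (for a concentration: within two and a half percent of the largest)

1. share of ring in all that became ring or open dimer or side product for dawn, dusk, summer, noon, in this order
2. how the row runs (rises, then falls / rises all the way / falls all the way / falls, then rises / hardly changes)

That even growth gives a reading of the ring rate, the ring gained per litre and hour while the ochre flask runs as a zero-order stretch: 0.0147 M h⁻¹. At this rate, 0.0735 M of ring stands after 5.0 h, less than the 0.10 M charged to dawn, the smallest charge asked. This reckoning therefore expects solid substrate to outlast the run in each flask, with equal concentrations in each and a flat row, but it gives no level, since side product was not read.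

The forecast gives 98%, 98%, 98%, 98%, shape hardly changes, on the ground that “Extra solid therefore only acts as a reservoir.”

The flasks give 92.6%, 92.6%, 92.6%, 92.6%. The row hardly changes, as forecast, and its level lies 5.4 percentage points lower; at 5.00 h, dawn holds side product 4.84% beside open dimer 1.04%.

    starting material → ring (k = 12.6 h⁻¹)
    2 starting material → open dimer (k = 71.4 L mol⁻¹ h⁻¹)
    solid substrate ⇌ starting material, rate k3*(cs3 - [starting material]) while solid is left; crystals form when [starting material] > cs3 (solubility = 0.0520 M, k = 0.316 h⁻¹)
    starting material + ring → side product (k = 10.9 L mol⁻¹ h⁻¹)

In dawn, the half-life of starting material by its step to ring, 0.055 h at 2.50 h, is short against the 5.0 h of the run, and at 5.00 h starting material is made and used, each step taken net, at a ratio of 0.999, a steady state. The ring rate read from ochre, over that step's constant 12.6 h⁻¹, gives c(starting material) = 0.00117 M, and at 5.00 h dawn holds 0.00118 M and noon 0.00118 M, with c(ring) at 0.0732 M in dawn and 0.0732 M in noon against 0.0735 M from the ring rate.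

(The runs come from a simulation with constants of no real substance.)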